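**Plan**

1. Retrosynthesis: the two silyl ethers go last; the C9–C11 bond is cut (B-alkyl Suzuki coupling of a C8=C9 enol triflate with a C5 side-chain borane); 7α-OH and 6β-OAc are traced back to the ene-dione C6(=O)–C7=C8–C9(=O); the C10–C1 and C4–C5 bonds of ring A are then cut together ([4+2]).
2. Enabling feature: ring B (C5–C10) carries oxygen at C6, an sp2 carbon at C9, methyl groups on C8 and C10 and hydrogen on C5 and C7. This is the pattern of 2,6-dimethyl-1,4-benzoquinone (1), whose C2=C3 bond becomes the C10–C5 ring-fusion bond. Ring A (C1–C5, C10), with its gem-dimethyl C4 and three CH2 groups, is 4-methylpenta-1,3-diene (2).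
3. Forward: ring B is bought as 1; ring A is closed on it in step 1 by a catalytic enantioselective Diels–Alder reaction, the only ring-forming step. Then follow C5 epimerisation, C6 reduction and acetylation, C7 hydroxylation, hydrogenation of the ring A alkene, C9 enol triflate, side chain, desilylation.
4. Stereochemistry: C10 from the chiral Lewis acid; C5 by epimerisation to the trans ring fusion; C6 by α-face hydride delivery; C7 by anti (axial) conjugate borylation with retentive oxidation; the 13Z alkene from a commercial (Z)-enynol.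

Key step: step 1

Remark on numbering: the labdane numbering of the target is used for all bicyclic compounds (ring A = C1–C5 + C10, ring B = C5–C10; β = the face of the C10 methyl group).

Assumption: the (R)-oxazaborolidinium catalyst is taken to expose the quinone face that leads to the (8aS)-adduct 3; if the first adduct proves antipodal, the (S)-catalyst is used with no other change.

**Route**

Step 1
Reactants: 1 2,6-dimethyl-1,4-benzoquinone; 2 4-methylpenta-1,3-diene
Product: 3 cis-fused adduct (4aR,8aS)-2,5,5,8a-tetramethyl-4a,5,8,8a-tetrahydronaphthalene-1,4-dione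
Conditions: (R)-o-tolyl-CBS-oxazaborolidine·Tf2NH (20 mol %), 2 (5 equiv), CH2Cl2, −78 → −20 °C
Reagents that add atoms: none
Why: The cationic oxazaborolidinium Lewis acid binds the less hindered, more basic quinone carbonyl flanked by two C–H (the later C6=O), which makes the methyl-bearing β-carbon (later C10) the most electrophilic site; the unsubstituted diene terminus (C1) bonds there first and the CMe2 terminus (C4) closes onto the H-bearing carbon (C5) in a concerted but strongly asynchronous [4+2] cycloaddition. The closest known reaction type is the chiral oxazaborolidinium-catalysed quinone Diels–Alder reaction. Ring A (C1–C5, C10) is closed in the suprafacial [4π+2π] mode, so the ring fusion is cis. C10 is set by the catalyst-controlled π-face of the quinone, while C5 follows from suprafacial addition and is corrected in step 2; endo/exo is immaterial because neither diene terminus carries a stereo-differentiating substituent, and the two C=C bonds of 1 are homotopic. The regiochemistry needed (CMe2 terminus on C5, not on C10) is secured by the Lewis-acid polarisation and by the steric impossibility of joining the CMe2 terminus to the methyl-bearing carbon. The (Z)-methyl group of 2 slows the reaction, which is why the cationic catalyst, excess diene and a slow warm-up are used.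

Step 2
Reactants: 3 cis-fused adduct
Product: 4 trans-fused ene-dione (4aS,8aS)-2,5,5,8a-tetramethyl-4a,5,8,8a-tetrahydronaphthalene-1,4-dione
Conditions: DBU (0.2 equiv), toluene, 23 °C; 4 separated, recovered 3 resubmitted
Reagents that add atoms: none
Why: Base-mediated epimerisation under thermodynamic control: C5–H is α to the C6 carbonyl and vinylogously acidified by the C9 carbonyl, so reversible formation of the cross-conjugated dienolate should deliver the trans ring fusion (5α-H, 10β-CH3), in which both ring A bonds are equatorial on ring B; C10 is quaternary and untouched.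

Step 3
Reactants: 4 trans-fused ene-dione
Product: 5 6β-hydroxy enone (4R,4aS,8aS)-4-hydroxy-2,5,5,8a-tetramethyl-4a,5,8,8a-tetrahydronaphthalen-1(4H)-one
Conditions: NaBH4, CeCl3·7H2O, MeOH, −78 °C, run directly on fresh 4
Reagents that add atoms: none
Why: Luche 1,2-reduction takes the more Lewis-basic and less hindered C6 carbonyl (C9=O lies between the quaternary C10 and the methyl-bearing C8), and hydride enters from the α-face because the β-face of C6 is blocked by the syn-axial C10 and 4β methyl groups, which gives the axial 6β-alcohol and removes the acidity of C5–H.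

Step 4
Reactants: 5 6β-hydroxy enone
Product: 6 6β-acetoxy enone (acetate of 5; 6β-acetoxy-4,4,8,10β-tetramethyl-5α-decala-2,7-dien-9-one)
Conditions: Ac2O, DMAP (0.2 equiv), pyridine, CH2Cl2, 40 °C
Reagents that add atoms: acetic anhydride, CC(=O)OC(C)=O
Why: DMAP-catalysed acylation of the hindered axial alcohol; as no other hydroxyl is present, the acetate of the target is placed unambiguously on O6 at this stage.

Step 5
Reactants: 6 6β-acetoxy enone
Product: 8 6β-acetoxy-7α-hydroxy-4,4,8α,10β-tetramethyl-5α-decal-2-en-9-one, via β-boryl ketone 7 (not isolated)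
Conditions: B2pin2 (1.1 equiv), CuCl (5 mol %), Xantphos (5 mol %), NaOtBu (10 mol %), MeOH (2 equiv), THF, 23 °C; then NaBO3·4H2O, THF/H2O, 0 → 23 °C
Reagents that add atoms: bis(pinacolato)diboron, CC1(C)OB(OC1(C)C)B1OC(C)(C)C(C)(C)O1 (boron kept only in 7); sodium perborate, O=BO[O-].[Na+] (supplies the C7 oxygen)
Why: Copper-catalysed conjugate borylation places boron on C7 anti to the pseudo-axial 6β-acetate and in the stereoelectronically preferred axial (α) direction, and the C–B oxidation proceeds with retention to give the 7α-alcohol; C8 settles as the equatorial methyl epimer and is destroyed again in step 8.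

Step 6
Reactants: 8 β-hydroxy ketone
Product: 9 6β-acetoxy-7α-hydroxy-4,4,8α,10β-tetramethyl-5α-decalin-9-one
Conditions: H2 (1 atm), 10 % Pd/C, EtOAc, 23 °C
Reagents that add atoms: none
Why: Heterogeneous catalytic hydrogenation of the only C=C bond present (the cis-disubstituted C2=C3 alkene left by the cycloaddition); ketone, ester and alcohol are inert under these conditions.

Step 7
Reactants: 9 saturated β-hydroxy ketone
Product: 10 6β-acetoxy-7α-(triethylsilyloxy)-4,4,8α,10β-tetramethyl-5α-decalin-9-one
Conditions: TESOTf, 2,6-lutidine, CH2Cl2, −78 → 0 °C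
Reagents that add atoms: triethylsilyl trifluoromethanesulfonate, CC[Si](CC)(CC)OS(=O)(=O)C(F)(F)F
Why: Silylation of the free 7α-OH with a silyl triflate and a hindered base masks the β-hydroxy ketone against retro-aldol cleavage in the next step and keeps O6 and O7 differentiated.

Step 8
Reactants: 10 silyl ether ketone
Product: 12 6β-acetoxy-7α-(triethylsilyloxy)-4,4,8,10β-tetramethyl-5α-decal-8-en-9-yl trifluoromethanesulfonate, via potassium enolate 11 (not isolated)
Conditions: KHMDS (1.1 equiv), THF, −78 °C; then PhNTf2, −78 → 0 °C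
Reagents that add atoms: N-phenyl-bis(trifluoromethanesulfonimide), O=S(=O)(N(c1ccccc1)S(=O)(=O)C(F)(F)F)C(F)(F)F
Why: Enol triflate formation: C10 is quaternary, so the C9 ketone can enolise only towards C8, and O-sulfonylation of the enolate gives the tetrasubstituted C8=C9 triflate regiospecifically; the ketone is far more acidic than the acetate, and the low temperature should suppress loss of the β-silyloxy group.

Step 9
Reactants: 13 (2Z)-3-methylpent-2-en-4-yn-1-ol
Product: 14 tert-butyldimethyl{[(2Z)-3-methylpent-2-en-4-yn-1-yl]oxy}silane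
Conditions: TBSCl, imidazole, CH2Cl2, 0 → 23 °C
Reagents that add atoms: tert-butyldimethylsilyl chloride, CC(C)(C)[Si](C)(C)Cl
Why: Standard silylation of the primary allylic alcohol; the (Z)-alkene of the commercial enynol is not touched.

Step 10
Reactants: 14 silyl enyne
Product: 15 tert-butyldimethyl{[(2Z)-3-methylpenta-2,4-dien-1-yl]oxy}silane
Conditions: H2 (1 atm), Lindlar catalyst, quinoline, hexane, 0 → 23 °C
Reagents that add atoms: none
Why: Lindlar semi-hydrogenation stops the terminal alkyne at the vinyl stage, and the poisoned catalyst leaves the trisubstituted (Z)-alkene and its geometry intact.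

Step 11
Reactants: 12 enol triflate; 15 silyl diene
Product: 17 (13Z)-15-(tert-butyldimethylsilyloxy)-7α-(triethylsilyloxy)labda-8,13-dien-6β-yl acetate, via alkylborane 16 (not isolated)
Conditions: 15 (1.3 equiv), 9-BBN, THF, 0 → 23 °C; then 12, Pd(dppf)Cl2 (10 mol %), AsPh3 (10 mol %), Cs2CO3, DMF/H2O, 23 → 50 °C
Reagents that add atoms: 9-borabicyclo[3.3.1]nonane, B1C2CCCC1CCC2 (boron kept only in 16)
Why: 9-BBN hydroborates the monosubstituted vinyl group at its terminal carbon (the trisubstituted alkene is too hindered), and the primary alkylborane undergoes B-alkyl Suzuki–Miyaura coupling with the enol triflate, which forms C9–C11 and fixes the tetrasubstituted C8=C9 alkene while the 13Z geometry is carried over unchanged.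

Step 12
Reactants: 17 bis-silyl ether
Product: 18 (13Z)-7α,15-dihydroxylabda-8,13-dien-6β-yl acetate (5S,6S,7S,10S), the target
Conditions: TBAF (3 equiv), THF, 0 → 23 °C
Reagents that add atoms: none
Why: Fluoride-mediated desilylation frees O7 and O15; the acetate cannot migrate from O6 to O7 because the two oxygens are trans-diaxial on the rigid trans-fused ring B.

**Compound list**

1 | 2,6-dimethyl-1,4-benzoquinone | CC1=CC(=O)C=C(C)C1=O | starting material
2 | 4-methylpenta-1,3-diene | CC(C)=CC=C | starting material
3 | (4aR,8aS)-2,5,5,8a-tetramethyl-4a,5,8,8a-tetrahydronaphthalene-1,4-dione (cis-fused) | O=C1C=C(C)C(=O)[C@@]2(C)CC=CC(C)(C)[C@@H]12 | intermediate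
4 | (4aS,8aS)-2,5,5,8a-tetramethyl-4a,5,8,8a-tetrahydronaphthalene-1,4-dione (trans-fused) | O=C1C=C(C)C(=O)[C@@]2(C)CC=CC(C)(C)[C@H]12 | intermediate
5 | (4R,4aS,8aS)-4-hydroxy-2,5,5,8a-tetramethyl-4a,5,8,8a-tetrahydronaphthalen-1(4H)-one (6β-OH) | O[C@@H]1C=C(C)C(=O)[C@@]2(C)CC=CC(C)(C)[C@H]12 | intermediate
6 | 6β-acetoxy-4,4,8,10β-tetramethyl-5α-decala-2,7-dien-9-one | CC(=O)O[C@@H]1C=C(C)C(=O)[C@@]2(C)CC=CC(C)(C)[C@H]12 | intermediate
7 | 6β-acetoxy-7α-(pinacolatoboryl)-4,4,8α,10β-tetramethyl-5α-decal-2-en-9-one | CC(=O)O[C@@H]1[C@@H](B3OC(C)(C)C(C)(C)O3)[C@@H](C)C(=O)[C@@]2(C)CC=CC(C)(C)[C@H]12 | intermediate (not isolated)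
8 | 6β-acetoxy-7α-hydroxy-4,4,8α,10β-tetramethyl-5α-decal-2-en-9-one | CC(=O)O[C@@H]1[C@@H](O)[C@@H](C)C(=O)[C@@]2(C)CC=CC(C)(C)[C@H]12 | intermediate
9 | 6β-acetoxy-7α-hydroxy-4,4,8α,10β-tetramethyl-5α-decalin-9-one | CC(=O)O[C@@H]1[C@@H](O)[C@@H](C)C(=O)[C@@]2(C)CCCC(C)(C)[C@H]12 | intermediate
10 | 6β-acetoxy-7α-(triethylsilyloxy)-4,4,8α,10β-tetramethyl-5α-decalin-9-one | CC(=O)O[C@@H]1[C@@H](O[Si](CC)(CC)CC)[C@@H](C)C(=O)[C@@]2(C)CCCC(C)(C)[C@H]12 | intermediate
11 | potassium C8=C9 enolate of 10 | CC(=O)O[C@@H]1[C@@H](O[Si](CC)(CC)CC)C(C)=C([O-])[C@@]2(C)CCCC(C)(C)[C@H]12.[K+] | intermediate (not isolated)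
12 | 6β-acetoxy-7α-(triethylsilyloxy)-4,4,8,10β-tetramethyl-5α-decal-8-en-9-yl trifluoromethanesulfonate | CC(=O)O[C@@H]1[C@@H](O[Si](CC)(CC)CC)C(C)=C(OS(=O)(=O)C(F)(F)F)[C@@]2(C)CCCC(C)(C)[C@H]12 | intermediate
13 | (2Z)-3-methylpent-2-en-4-yn-1-ol | C#C/C(C)=C\CO | starting material
14 | tert-butyldimethyl{[(2Z)-3-methylpent-2-en-4-yn-1-yl]oxy}silane | C#C/C(C)=C\CO[Si](C)(C)C(C)(C)C | intermediate
15 | tert-butyldimethyl{[(2Z)-3-methylpenta-2,4-dien-1-yl]oxy}silane | C=C/C(C)=C\CO[Si](C)(C)C(C)(C)C | intermediate
16 | 9-[(3Z)-5-(tert-butyldimethylsilyloxy)-3-methylpent-3-en-1-yl]-9-borabicyclo[3.3.1]nonane | CC(C)(C)[Si](C)(C)OC/C=C(C)\CCB1C2CCCC1CCC2 | intermediate (not isolated)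
17 | (13Z)-15-(tert-butyldimethylsilyloxy)-7α-(triethylsilyloxy)labda-8,13-dien-6β-yl acetate | CC(=O)O[C@@H]1[C@@H](O[Si](CC)(CC)CC)C(C)=C(CC/C(C)=C\CO[Si](C)(C)C(C)(C)C)[C@@]2(C)CCCC(C)(C)[C@H]12 | intermediate
18 | (13Z)-7α,15-dihydroxylabda-8,13-dien-6β-yl acetate | CC(=O)O[C@@H]1[C@@H](O)C(C)=C(CC/C(C)=C\CO)[C@@]2(C)CCCC(C)(C)[C@H]12 | target

**Step count and risks**

Total step count: 12. Longest linear sequence: 10 (steps 1–8, 11, 12).

Three steps most likely to fail:

1. Step 1. The (Z)-methyl group of the CMe2 terminus disfavours the s-cis diene conformer, so the cycloaddition may be too slow. Under the cationic Lewis acid the diene may instead polymerise, or an ion pair may collapse to [2+2] or O-alkylated products. The fallback sets out from 1 and replaces the hydrocarbon diene by a far more nucleophilic 2-silyloxy diene, whose extra oxygen is removed afterwards. Commercial mesityl oxide is deprotonated kinetically at the acetyl methyl group (LDA, THF, −78 °C) and silylated with TIPSOTf to give 4-methyl-2-(triisopropylsilyloxy)penta-1,3-diene F1. With the same oxazaborolidinium catalyst, F1 and 1 should give the cis-fused silyl enol ether adduct F2. This may go by cycloaddition or by a stepwise Mukaiyama–Michael/Michael sequence; in either case C10 is fixed in the first, catalyst-controlled C–C bond formation. CsF and PhNTf2 in DME convert the silyl enol ether into the enol triflate F3. Palladium-catalysed formate reduction (Pd(OAc)2, PPh3, HCO2H, Bu3N, DMF) replaces the triflate by hydrogen and returns to the route at 3.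

2. Step 2. Ring B of the ene-dione is flattened by four sp2 carbons, so the cis/trans equilibrium may not lie far enough on the trans side and the inversion at C5 may stay incomplete. The fallback sets out from 3 and moves the equilibration to a saturated ring B. Zn in AcOH reduces the ene-dione double bond to give the cis-fused saturated 6,9-dione F4. NaOMe in MeOH then equilibrates C5 (and C8) in a chair-shaped ring B to the trans-fused dione F5. NaBH4 (MeOH, −40 °C) reduces the less hindered C6 carbonyl from the α-face to the 6β-alcohol F6, and Ac2O/DMAP gives the acetate F7. TMSOTf/Et3N forms the C8=C9 trimethylsilyl enol ether F8, and Saegusa–Ito oxidation (Pd(OAc)2, MeCN) restores the C7=C8 enone. This comes back to the route at 6.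

3. Step 5. The C7 boronate stands anti-periplanar to the 6β-acetate, so β-elimination with loss of the acetate may compete with oxidation; borylation of the α-methyl enone may also be sluggish. The fallback sets out from 6 and introduces the C7 oxygen as an epoxide. Nucleophilic epoxidation (t-BuOOH, DBU, CH2Cl2) anti to the 6β-acetate should give the 7α,8α-epoxy ketone F9. Reductive opening of the α,β-epoxy ketone at C8 with SmI2 (THF/MeOH, −78 °C) leaves the C7–O bond untouched and gives the β-hydroxy ketone, which is 8, where the route is rejoined.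

**Further compounds**

F1 | step 1 | 4-methyl-2-(triisopropylsilyloxy)penta-1,3-diene | C=C(O[Si](C(C)C)(C(C)C)C(C)C)C=C(C)C
F2 | step 1 | (4aR,8aS)-2,5,5,8a-tetramethyl-7-(triisopropylsilyloxy)-4a,5,8,8a-tetrahydronaphthalene-1,4-dione | O=C1C=C(C)C(=O)[C@@]2(C)CC(O[Si](C(C)C)(C(C)C)C(C)C)=CC(C)(C)[C@@H]12
F3 | step 1 | (4aR,8aS)-3,5,5,8a-tetramethyl-1,4-dioxo-1,4,4a,5,8,8a-hexahydronaphthalen-7-yl trifluoromethanesulfonate (numbered as in F2) | O=C1C=C(C)C(=O)[C@@]2(C)CC(OS(=O)(=O)C(F)(F)F)=CC(C)(C)[C@@H]12
F4 | step 2 | cis-fused 4,4,8,10β-tetramethyl-5β-decal-2-ene-6,9-dione (C8 epimers) | O=C1CC(C)C(=O)[C@@]2(C)CC=CC(C)(C)[C@@H]12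
F5 | step 2 | trans-fused 4,4,8α,10β-tetramethyl-5α-decal-2-ene-6,9-dione | O=C1C[C@@H](C)C(=O)[C@@]2(C)CC=CC(C)(C)[C@H]12
F6 | step 2 | 6β-hydroxy-4,4,8α,10β-tetramethyl-5α-decal-2-en-9-one | O[C@@H]1C[C@@H](C)C(=O)[C@@]2(C)CC=CC(C)(C)[C@H]12
F7 | step 2 | 6β-acetoxy-4,4,8α,10β-tetramethyl-5α-decal-2-en-9-one | CC(=O)O[C@@H]1C[C@@H](C)C(=O)[C@@]2(C)CC=CC(C)(C)[C@H]12
F8 | step 2 | 6β-acetoxy-4,4,8,10β-tetramethyl-9-(trimethylsilyloxy)-5α-decala-2,8-diene | CC(=O)O[C@@H]1CC(C)=C(O[Si](C)(C)C)[C@@]2(C)CC=CC(C)(C)[C@H]12
F9 | step 5 | 6β-acetoxy-7α,8α-epoxy-4,4,8,10β-tetramethyl-5α-decal-2-en-9-one | CC(=O)O[C@@H]1[C@H]3O[C@@]3(C)C(=O)[C@@]2(C)CC=CC(C)(C)[C@H]12
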